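**Target:** 4-[(2S,3S)-3-(hydroxymethyl)-7-[(E)-3-hydroxyprop-1-enyl]-5-methoxy-2,3-dihydro-1,4-benzodioxin-2-yl]-2,6-dimethoxyphenol, the trans-2-aryl-3-hydroxymethyl benzodioxane.

Assumption: compounds 1, 2, 4, 6, 8, 10, 11, 16, 17 and 19 are purchased.

## Retrosynthetic overview

1. The (E)-hydroxypropenyl chain is disconnected by Suzuki coupling: 7-bromobenzodioxane 15 + vinylboronate 21.
2. The dioxane ring is opened at O1–C2: intramolecular 1,6-oxa-Michael addition of the catechol OH onto a syringyl p-quinone methide generated from aryl-glycerol β-aryl ether 14 (C-3 already set; C-2 set trans in the closure).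
3. 14 comes from an Evans syn-glycolate aldol of aryloxyacetyl imide 9 with acetylsyringaldehyde 12, then LiBH4.
4. 9 comes from 5-bromo-o-vanillin 4: its only OH is alkylated with bromoacetyl auxiliary 3, and the CHO becomes the second phenol oxygen by Baeyer–Villiger oxidation.
5. Ring order: both arenes are bought; the 1,4-dioxane ring is the only ring formed (step 8).

## Route

**Step 1**
Reactants: 1 (R)-4-benzyloxazolidin-2-one; 2 bromoacetyl bromide
Product: 3 (R)-4-benzyl-3-(2-bromoacetyl)oxazolidin-2-one
Conditions: n-BuLi, THF, −78 °C; then 2, −78 → 0 °C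
Reagents that add atoms: bromoacetyl bromide (2), O=C(Br)CBr
Why: N-acylation of the lithiated oxazolidinone occurs at the acyl bromide, far faster than at the alkyl bromide; the auxiliary stereocentre is untouched.

**Step 2**
Reactants: 4 5-bromo-2-hydroxy-3-methoxybenzaldehyde; 3
Product: 5 (R)-4-benzyl-3-[2-(4-bromo-2-formyl-6-methoxyphenoxy)acetyl]oxazolidin-2-one
Conditions: K2CO3, KI (cat.), DMF, 0 °C → rt
Reagents that add atoms: none (both partners are numbered reactants)
Why: Williamson ether synthesis (phenoxide SN2 on the α-bromo imide); 4 has a single OH, so the oxygen para to Br, the future O-4 of the benzodioxane, is alkylated unambiguously.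

**Step 3**
Reactants: 5; 6 mCPBA
Product: 7 (R)-4-benzyl-3-[2-(4-bromo-2-hydroxy-6-methoxyphenoxy)acetyl]oxazolidin-2-one
Conditions: mCPBA, CH2Cl2, rt; then TsOH (cat.), MeOH, rt
Reagents that add atoms: mCPBA (6), O=C(OO)c1cccc(Cl)c1 (supplies the phenolic O; the formyl carbon leaves as methyl formate)
Why: Baeyer–Villiger oxidation of an ortho-alkoxybenzaldehyde proceeds by aryl migration to the aryl formate, and acid methanolysis frees the phenol without base, so the imide is not attacked.

**Step 4**
Reactants: 7; 8 pivaloyl chloride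
Product: 9 (R)-4-benzyl-3-[2-(4-bromo-2-methoxy-6-pivaloyloxyphenoxy)acetyl]oxazolidin-2-one
Conditions: PivCl, pyridine, DMAP (cat.), CH2Cl2, 0 °C
Reagents that add atoms: pivaloyl chloride (8), CC(C)(C)C(=O)Cl
Why: Phenol acylation; the pivalate has no α-H, so it is inert in the boron aldol, and it is removed later in the hydride step.

**Step 5**
Reactants: 10 syringaldehyde; 11 acetic anhydride
Product: 12 4-acetoxy-3,5-dimethoxybenzaldehyde
Conditions: Ac2O, pyridine, DMAP (cat.), CH2Cl2, rt
Reagents that add atoms: acetic anhydride (11), CC(=O)OC(C)=O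
Why: Phenol acetylation masks the acidic OH for the aldol and makes the aldehyde more electrophilic.

**Step 6**
Reactants: 9; 12
Product: 13 (R)-4-benzyl-3-[(2R,3S)-3-(4-acetoxy-3,5-dimethoxyphenyl)-2-(4-bromo-2-methoxy-6-pivaloyloxyphenoxy)-3-hydroxypropanoyl]oxazolidin-2-one
Conditions: Bu2BOTf, i-Pr2NEt, CH2Cl2, −78 → 0 °C; then 12, −78 → 0 °C; pH 7 buffer/MeOH/H2O2, 0 °C
Reagents that add atoms: none
Why: Evans syn aldol of the (Z)-boron glycolate enolate through a Zimmerman–Traxler chair; the (R)-benzyl auxiliary blocks one enolate face and gives the (2R,3S) adduct, whose C-2 becomes C-3 (S) of the target (the descriptor changes only because C=O becomes CH2OH).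

**Step 7**
Reactants: 13
Product: 14 (1S,2S)-2-(4-bromo-2-hydroxy-6-methoxyphenoxy)-1-(4-hydroxy-3,5-dimethoxyphenyl)propane-1,3-diol
Conditions: LiBH4, THF/MeOH, 0 °C → rt
Reagents that add atoms: none
Why: Reductive cleavage of the N-acyl oxazolidinone to the primary alcohol (auxiliary recovered), with the aryl acetate and aryl pivalate cleaved in the same pot; the non-enolising hydride conditions leave the aryloxy-bearing stereocentre intact.

**Step 8**
Reactants: 14
Product: 15 4-[(2S,3S)-7-bromo-3-(hydroxymethyl)-5-methoxy-2,3-dihydro-1,4-benzodioxin-2-yl]-2,6-dimethoxyphenol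
Conditions: TMSBr, CH2Cl2, 0 °C → rt; then sat. aq NaHCO3, rt; TsOH (cat.), CH2Cl2, rt (to drive any cis isomer to trans)
Reagents that add atoms: none
Why: The benzylic bromide loses HBr to give the syringyl p-quinone methide, which the neighbouring phenol traps in a 6-exo intramolecular 1,6-oxa-Michael addition; the closure is reversible, so C-2 settles trans to the fixed C-3 (aryl and CH2OH both equatorial), giving (2S,3S).

**Step 9**
Reactants: 16 propargyl alcohol; 17 TBSCl
Product: 18 tert-butyldimethyl(prop-2-yn-1-yloxy)silane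
Conditions: TBSCl, imidazole, CH2Cl2, 0 °C → rt
Reagents that add atoms: TBSCl (17), CC(C)(C)[Si](C)(C)Cl
Why: Standard silylation removes the acidic OH before hydroboration.

**Step 10**
Reactants: 18; 19 pinacolborane
Product: 20 (E)-tert-butyldimethyl{[3-(4,4,5,5-tetramethyl-1,3,2-dioxaborolan-2-yl)allyl]oxy}silane
Conditions: HBpin, Cp2Zr(H)Cl (5 mol%), Et3N (10 mol%), neat, 60 °C
Reagents that add atoms: pinacolborane (19), CC1(C)OBOC1(C)C
Why: Zr-catalysed syn, anti-Markovnikov hydroboration of the terminal alkyne gives only the (E)-vinylboronate.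

**Step 11**
Reactants: 20
Product: 21 (E)-3-(4,4,5,5-tetramethyl-1,3,2-dioxaborolan-2-yl)prop-2-en-1-ol
Conditions: AcOH/THF/H2O (3:1:1), rt
Reagents that add atoms: none
Why: Mild acid desilylation of the primary TBS ether; fluoride is avoided so the Bpin group and the alkene geometry are preserved.

**Step 12**
Reactants: 15; 21
Product: 22 4-[(2S,3S)-3-(hydroxymethyl)-7-[(E)-3-hydroxyprop-1-enyl]-5-methoxy-2,3-dihydro-1,4-benzodioxin-2-yl]-2,6-dimethoxyphenol (target)
Conditions: XPhos Pd G3 (3 mol%), K3PO4 (aq), THF/H2O, degassed, 45 °C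
Reagents that add atoms: none (both partners are numbered reactants)
Why: Suzuki–Miyaura coupling with retention of the (E)-alkene; the active catalyst allows a low temperature for the electron-rich bromide, tolerating the free phenol and alcohols and leaving both stereocentres untouched.

## Compound list

1 | (R)-4-benzyloxazolidin-2-one | O=C1N[C@H](Cc2ccccc2)CO1 | starting material
2 | bromoacetyl bromide | O=C(Br)CBr | starting material
3 | (R)-4-benzyl-3-(2-bromoacetyl)oxazolidin-2-one | O=C(CBr)N1[C@H](Cc2ccccc2)COC1=O | intermediate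
4 | 5-bromo-2-hydroxy-3-methoxybenzaldehyde | COc1cc(Br)cc(C=O)c1O | starting material
5 | (R)-4-benzyl-3-[2-(4-bromo-2-formyl-6-methoxyphenoxy)acetyl]oxazolidin-2-one | COc1cc(Br)cc(C=O)c1OCC(=O)N1[C@H](Cc2ccccc2)COC1=O | intermediate
6 | mCPBA | O=C(OO)c1cccc(Cl)c1 | starting material (reagent)
7 | (R)-4-benzyl-3-[2-(4-bromo-2-hydroxy-6-methoxyphenoxy)acetyl]oxazolidin-2-one | COc1cc(Br)cc(O)c1OCC(=O)N1[C@H](Cc2ccccc2)COC1=O | intermediate
8 | pivaloyl chloride | CC(C)(C)C(=O)Cl | starting material (reagent)
9 | (R)-4-benzyl-3-[2-(4-bromo-2-methoxy-6-pivaloyloxyphenoxy)acetyl]oxazolidin-2-one | COc1cc(Br)cc(OC(=O)C(C)(C)C)c1OCC(=O)N1[C@H](Cc2ccccc2)COC1=O | intermediate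
10 | syringaldehyde | COc1cc(C=O)cc(OC)c1O | starting material
11 | acetic anhydride | CC(=O)OC(C)=O | starting material (reagent)
12 | 4-acetoxy-3,5-dimethoxybenzaldehyde | COc1cc(C=O)cc(OC)c1OC(C)=O | intermediate
13 | (R)-4-benzyl-3-[(2R,3S)-3-(4-acetoxy-3,5-dimethoxyphenyl)-2-(4-bromo-2-methoxy-6-pivaloyloxyphenoxy)-3-hydroxypropanoyl]oxazolidin-2-one | COc1cc([C@H](O)[C@@H](Oc2c(OC)cc(Br)cc2OC(=O)C(C)(C)C)C(=O)N2[C@H](Cc3ccccc3)COC2=O)cc(OC)c1OC(C)=O | intermediate
14 | (1S,2S)-2-(4-bromo-2-hydroxy-6-methoxyphenoxy)-1-(4-hydroxy-3,5-dimethoxyphenyl)propane-1,3-diol | COc1cc([C@H](O)[C@H](CO)Oc2c(O)cc(Br)cc2OC)cc(OC)c1O | intermediate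
15 | 4-[(2S,3S)-7-bromo-3-(hydroxymethyl)-5-methoxy-2,3-dihydro-1,4-benzodioxin-2-yl]-2,6-dimethoxyphenol | COc1cc([C@@H]2Oc3cc(Br)cc(OC)c3O[C@H]2CO)cc(OC)c1O | intermediate
16 | propargyl alcohol | C#CCO | starting material
17 | tert-butyldimethylsilyl chloride | CC(C)(C)[Si](C)(C)Cl | starting material (reagent)
18 | tert-butyldimethyl(prop-2-yn-1-yloxy)silane | C#CCO[Si](C)(C)C(C)(C)C | intermediate
19 | pinacolborane | CC1(C)OBOC1(C)C | starting material (reagent)
20 | (E)-tert-butyldimethyl{[3-(4,4,5,5-tetramethyl-1,3,2-dioxaborolan-2-yl)allyl]oxy}silane | CC(C)(C)[Si](C)(C)OC/C=C/B1OC(C)(C)C(C)(C)O1 | intermediate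
21 | (E)-3-(4,4,5,5-tetramethyl-1,3,2-dioxaborolan-2-yl)prop-2-en-1-ol | OC/C=C/B1OC(C)(C)C(C)(C)O1 | intermediate
22 | 4-[(2S,3S)-3-(hydroxymethyl)-7-[(E)-3-hydroxyprop-1-enyl]-5-methoxy-2,3-dihydro-1,4-benzodioxin-2-yl]-2,6-dimethoxyphenol | COc1cc([C@@H]2Oc3cc(/C=C/CO)cc(OC)c3O[C@H]2CO)cc(OC)c1O | target

## Step count

Total steps: 12.
Longest linear sequence: 8 (steps 1 → 2 → 3 → 4 → 6 → 7 → 8 → 12). The other branches are 5 (aldehyde 12) and 4 (boronate 21) steps to the target.

## Steps most likely to fail

1. **Step 3** (Baeyer–Villiger, then a free phenol next to the imide). Risks are H-migration to the benzoic acid and acyl transfer of the imide onto the new phenol to give a lactone. Fallback: attach the auxiliary last. Alkylate 4 with tert-butyl bromoacetate, do the Baeyer–Villiger/deformylation and pivaloylation on the ester, cleave with TFA, then couple the acid to 1 through the pivaloyl mixed anhydride (Et3N, LiCl) to reach 9.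

2. **Step 8** (quinone methide oxa-Michael closure). Risks are incomplete cyclisation, cis isomer, or quinone methide oligomerisation and tautomerisation. Fallback: a base-triggered quinone methide from a different precursor. Carry both phenols as TBS ethers instead of esters, acetylate the 7- and 9-OH after the LiBH4 step, then treat with TBAF: desilylation, 1,6-elimination of the benzylic acetate and oxa-Michael closure occur in one pot, and the 9-acetate is removed with K2CO3/MeOH.

3. **Step 12** (Suzuki coupling on an electron-rich bromide carrying a p-hydroxybenzyl aryl ether in aqueous base). Risks are ring opening or epimerisation through the phenoxide and protodeboronation. Fallback: Heck reaction of 15 with ethyl acrylate under anhydrous amine-base conditions (Pd(OAc)2, P(o-tol)3, Et3N, DMF), then DIBAL-H reduction of the (E)-cinnamate to the allylic alcohol.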